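## Retrosynthetic overview

1. The target comes from C4 methylation of a bicyclic α‑sulfinyl ester: the C–S bond is reduced to the ester enolate, MeI enters equatorially and the ester stays axial.
2. The bicycle comes from one radical cascade on an acyclic (6Z,10E)‑dienyl α‑sulfinyl ester. C4–C5 closes ring A, then C10–C9 closes ring B, and loss of a hydrogen atom from C17 leaves the C8 methylene.
3. The target has the C9 chain trans to the C10 methyl (9‑epi relative to the usual labdane pattern), so the C8=C9 olefin of the precursor must be Z; the sulfinyl group sets the absolute sense.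
4. The radical precursor comes from alkylation of methyl p‑tolylsulfinylacetate with a C14 chloro acid.
5. The chloro acid comes from copper‑catalysed opening of (R)‑β‑butyrolactone (sets C13) by a homoallylic Grignard reagent; the Z olefin is made by carbocupration of propyne and the E olefin by carboalumination of 5‑chloropent‑1‑yne, each extended with ethylene oxide.

Assumption: the target is read as (4R,5S,9S,10S,13R) in labdane numbering (used for positions throughout), and the hand of the sulfinyl group is chosen by trial to deliver the 5S,10S ring series in step 8; both enantiomers of the menthyl sulfinate are sold.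

## Route

Step 1
Reactants: 1 5-chloropent-1-yne; 2 ethylene oxide
Product: 4 (3E)-7-chloro-4-methylhept-3-en-1-ol, via alkenylalane 3 (not isolated)
Conditions: Me3Al, Cp2ZrCl2 (20 mol %), CH2Cl2, 0 °C to rt; n-BuLi, THF/hexane, −30 °C; 2, −30 °C to rt; cold dil. HCl
Reagents that add atoms: trimethylaluminium (C[Al](C)C)
Why: Negishi zirconium‑catalysed carboalumination adds methyl and aluminium syn across the alkyne (methyl on the internal carbon), and the derived alanate opens ethylene oxide with retention at the alkenyl carbon, which fixes the E olefin (future C10=C5) while the primary chloride stays untouched.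

Step 2
Reactants: 4 (3E)-7-chloro-4-methylhept-3-en-1-ol
Product: 5 (3E)-1-bromo-7-chloro-4-methylhept-3-ene
Conditions: CBr4, PPh3, CH2Cl2, 0 °C
Reagents that add atoms: tetrabromomethane (BrC(Br)(Br)Br)
Why: Appel reaction of a primary alcohol under neutral conditions, which leaves the trisubstituted olefin geometry and the chloride unchanged.

Step 3
Reactants: 5 (3E)-1-bromo-7-chloro-4-methylhept-3-ene; 6 propyne; 2 ethylene oxide
Product: 9 (3Z,7E)-11-chloro-4,8-dimethylundeca-3,7-dien-1-ol, via Grignard reagent 7 (not isolated), via alkenylcopper 8 (not isolated)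
Conditions: Mg, Et2O, 35 °C; CuBr·SMe2, Et2O/Me2S, −45 °C; 6, −25 °C; 1-pentynyllithium, HMPA, −40 °C; 2, −40 °C to rt; aq. NH4Cl
Reagents that add atoms: none
Why: Magnesium inserts into C–Br far faster than into C–Cl, Normant carbocupration adds the alkyl group and copper syn across propyne (copper on the terminal carbon), and the pentynyl cuprate opens ethylene oxide with retention, so the new C2 unit is cis to the alkyl chain and the olefin (future C8=C9) is Z.

Step 4
Reactants: 9 (3Z,7E)-11-chloro-4,8-dimethylundeca-3,7-dien-1-ol
Product: 10 (3Z,7E)-1-bromo-11-chloro-4,8-dimethylundeca-3,7-diene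
Conditions: CBr4, PPh3, CH2Cl2, 0 °C
Reagents that add atoms: tetrabromomethane (BrC(Br)(Br)Br)
Why: Appel reaction as in step 2, with no acid present that could isomerise the Z olefin.

Step 5
Reactants: 10 (3Z,7E)-1-bromo-11-chloro-4,8-dimethylundeca-3,7-diene; 11 (R)-β-butyrolactone
Product: 13 (3R,6Z,10E)-14-chloro-3,7,11-trimethyltetradeca-6,10-dienoic acid, via Grignard reagent 12 (not isolated)
Conditions: Mg, THF; 11, CuBr·SMe2 (5 mol %), THF/Me2S, −30 to 0 °C; cold dil. HCl
Reagents that add atoms: none
Why: Copper‑catalysed SN2 opening of the β‑lactone at its O‑alkyl carbon (Fujisawa‑type) proceeds with inversion, which converts the 4R lactone centre into the 3R methyl‑bearing carbon (C13 of the target) and gives the free acid directly.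

Step 6
Reactants: 14 methyl acetate
Product: 16 methyl (4-methylbenzenesulfinyl)acetate, via lithium enolate 15 (not isolated)
Conditions: LDA (2.1 equiv), THF, −78 °C; menthyl 4-methylbenzenesulfinate (crystalline diastereomer, enantiomer giving the drawn ring configuration of 20), −78 to −40 °C; aq. NH4Cl
Reagents that add atoms: menthyl 4-methylbenzenesulfinate (CC1CCC(C(C1)OS(=O)c2ccc(C)cc2)C(C)C)
Why: Andersen sulfoxide synthesis, in which the ester enolate displaces mentholate at sulfur with inversion to give the sulfoxide as one enantiomer, the second equivalent of enolate absorbing the acidic proton of the product.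

Step 7
Reactants: 13 (3R,6Z,10E)-14-chloro-3,7,11-trimethyltetradeca-6,10-dienoic acid; 16 methyl (4-methylbenzenesulfinyl)acetate
Product: 19 (3R,6Z,10E)-16-methoxy-3,7,11-trimethyl-15-(4-methylbenzenesulfinyl)-16-oxohexadeca-6,10-dienoic acid as both C15 epimers, via sodium enolate 17 (not isolated), via alkyl iodide 18 (not isolated)
Conditions: NaH (2.6 equiv), NaI (1 equiv), DMF, 0 to 40 °C; cold dil. HCl
Reagents that add atoms: none
Why: Finkelstein exchange followed by enolate alkylation, in which the stabilised carbanion outcompetes the carboxylate for the primary iodide; the new C15 centre need not be controlled because it becomes the radical carbon, sulfur is untouched, and 40 °C is below the temperature of sulfoxide syn‑elimination.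

Step 8
Reactants: 19 (3R,6Z,10E)-16-methoxy-3,7,11-trimethyl-15-(4-methylbenzenesulfinyl)-16-oxohexadeca-6,10-dienoic acid
Product: 20 (3R)-5-[(1S,4aS,5S,8aS)-5-(methoxycarbonyl)-8a-methyl-5-(4-methylbenzenesulfinyl)-2-methylidenedecahydronaphthalen-1-yl]-3-methylpentanoic acid
Conditions: Ru(bpy)3(PF6)2 (2 mol %), Co(dmgH)2(py)Cl (5 mol %), Cs2CO3 (2.5 equiv), DMF, blue LEDs, 20 °C, Ar; cold dil. HCl
Reagents that add atoms: none
Why: Proposed new method: Cs2CO3 forms the α‑sulfinyl ester enolate, which photoexcited Ru(bpy)3(PF6)2 oxidises (it cannot oxidise the carboxylate) to an electrophilic tertiary radical at C4; 6‑endo attack on the E olefin through a chair gives the C10 radical with C5–H trans to the C10 methyl, a second chair 6‑endo closure onto the Z olefin places the side chain axial at C9 (anti to C20), and divalent cobalt from Co(dmgH)2(py)Cl removes a hydrogen atom from the C17 methyl of the C8 radical to give the exocyclic methylene with release of H2; the sulfinyl group of the chosen hand (S–O turned away from the ester, p‑tolyl blocking one face, sulfinyl pseudo‑equatorial) selects the 5S,10S ring series and the minor ring diastereomer is removed by chromatography at this stage; the closest known reactions are the Mn(OAc)3/Cu(OAc)2 oxidative polyene cyclisation, its auxiliary‑controlled β‑keto sulfoxide variant, and photoredox/cobaloxime acceptorless dehydrogenation to the less substituted alkene.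

Step 9
Reactants: 20 (3R)-5-[(1S,4aS,5S,8aS)-5-(methoxycarbonyl)-8a-methyl-5-(4-methylbenzenesulfinyl)-2-methylidenedecahydronaphthalen-1-yl]-3-methylpentanoic acid
Product: 22 (3R)-5-[(1S,4aS,5R,8aS)-5-(methoxycarbonyl)-5,8a-dimethyl-2-methylidenedecahydronaphthalen-1-yl]-3-methylpentanoic acid, via dilithium enolate 21 (not isolated)
Conditions: lithium 4,4'-di-tert-butylbiphenylide (3.2 equiv), THF, −78 °C; MeI (5 equiv), DMPU, −78 to −30 °C; cold dil. HCl
Reagents that add atoms: iodomethane (CI)
Why: Reductive desulfinylation with enolate alkylation: two‑electron cleavage of the activated C4–S bond gives the C4 ester enolate regiospecifically (the acid is present as its unreactive lithium carboxylate), and MeI attacks the face opposite the axial C10 methyl, so the new methyl is equatorial and the ester axial (4R), as in classical C4 alkylations of 10‑methyl‑trans‑decalin esters.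

## Compound list

1 | 5-chloropent-1-yne | ClCCCC#C | starting material
2 | ethylene oxide | C1CO1 | starting material
3 | [(1E)-5-chloro-2-methylpent-1-en-1-yl]dimethylalane | C[Al](C)/C=C(\C)CCCCl | intermediate
4 | (3E)-7-chloro-4-methylhept-3-en-1-ol | OCC/C=C(\C)CCCCl | intermediate
5 | (3E)-1-bromo-7-chloro-4-methylhept-3-ene | BrCC/C=C(\C)CCCCl | intermediate
6 | propyne | CC#C | starting material
7 | [(3E)-7-chloro-4-methylhept-3-en-1-yl]magnesium bromide | Br[Mg]CC/C=C(\C)CCCCl | intermediate
8 | [(1Z,5E)-9-chloro-2,6-dimethylnona-1,5-dien-1-yl]copper | [Cu]/C=C(/C)CC/C=C(\C)CCCCl | intermediate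
9 | (3Z,7E)-11-chloro-4,8-dimethylundeca-3,7-dien-1-ol | OCC/C=C(/C)CC/C=C(\C)CCCCl | intermediate
10 | (3Z,7E)-1-bromo-11-chloro-4,8-dimethylundeca-3,7-diene | BrCC/C=C(/C)CC/C=C(\C)CCCCl | intermediate
11 | (R)-β-butyrolactone, (4R)-4-methyloxetan-2-one | C[C@@H]1CC(=O)O1 | starting material
12 | [(3Z,7E)-11-chloro-4,8-dimethylundeca-3,7-dien-1-yl]magnesium bromide | Br[Mg]CC/C=C(/C)CC/C=C(\C)CCCCl | intermediate
13 | (3R,6Z,10E)-14-chloro-3,7,11-trimethyltetradeca-6,10-dienoic acid | OC(=O)C[C@H](C)CC/C=C(/C)CC/C=C(\C)CCCCl | intermediate
14 | methyl acetate | COC(C)=O | starting material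
15 | lithium enolate of methyl acetate | [Li]OC(=C)OC | intermediate
16 | methyl (4-methylbenzenesulfinyl)acetate (one enantiomer; sulfinyl and menthyl stereocentres left unspecified in the SMILES throughout) | COC(=O)CS(=O)c1ccc(C)cc1 | intermediate
17 | sodium enolate of 16 | [Na]OC(OC)=CS(=O)c1ccc(C)cc1 | intermediate
18 | sodium (3R,6Z,10E)-14-iodo-3,7,11-trimethyltetradeca-6,10-dienoate | [Na+].[O-]C(=O)C[C@H](C)CC/C=C(/C)CC/C=C(\C)CCCI | intermediate
19 | (3R,6Z,10E)-16-methoxy-3,7,11-trimethyl-15-(4-methylbenzenesulfinyl)-16-oxohexadeca-6,10-dienoic acid, both C15 epimers | OC(=O)C[C@H](C)CC/C=C(/C)CC/C=C(\C)CCCC(C(=O)OC)S(=O)c1ccc(C)cc1 | intermediate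
20 | (3R)-5-[(1S,4aS,5S,8aS)-5-(methoxycarbonyl)-8a-methyl-5-(4-methylbenzenesulfinyl)-2-methylidenedecahydronaphthalen-1-yl]-3-methylpentanoic acid; sulfinyl equatorial, sulfur unchanged in space from 16 | C=C1CC[C@H]2[C@@](C)(CCC[C@@]2(S(=O)c3ccc(C)cc3)C(=O)OC)[C@H]1CC[C@@H](C)CC(=O)O | intermediate
21 | dilithium salt of the desulfinylated bicycle: C4 ester enolate and C15 carboxylate | C=C1CC[C@H]2[C@@](C)(CCCC2=C(OC)O[Li])[C@H]1CC[C@@H](C)CC(=O)O[Li] | intermediate
22 | (3R)-5-[(1S,4aS,5R,8aS)-5-(methoxycarbonyl)-5,8a-dimethyl-2-methylidenedecahydronaphthalen-1-yl]-3-methylpentanoic acid (CNP0135192.3) | C=C1CC[C@H]2[C@@](C)(CCC[C@@]2(C)C(=O)OC)[C@H]1CC[C@@H](C)CC(=O)O | target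

## Step count and risks

Total: 9 steps. Longest linear sequence: 8 steps (1, 2, 3, 4, 5, 7, 8, 9); step 6 is a one‑step side branch.

**Step 8 (most likely to fail).** The radical generation, both 6‑endo closures, the sense and size of the sulfoxide induction and the site of hydrogen‑atom loss are all untested on this substrate; cobalt may also quench the C4 or C10 radical before cyclisation. The fallback makes the radical by chlorine‑atom transfer and forms the olefin in a separate elimination. It sets out from 19 (with the sulfinyl configuration that delivers F2), which is chlorinated at the activated carbon (NCS, K2CO3, CH2Cl2) to the α‑chloro‑α‑sulfinyl ester F1. A CuCl/tris(2‑pyridylmethyl)amine atom‑transfer bicyclisation (monovalent copper abstracts chlorine, the divalent copper chloride returns it to the C8 radical) gives the tertiary C8 chloride F2 with the same chair‑controlled ring stereochemistry. Hofmann‑selective E2 elimination toward the methyl group with KOt‑Bu in t‑BuOH/THF comes back to the route at 20.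

**Step 9.** The radical anion could attack the ester, and the hindered enolate could be protonated or O‑methylated instead of C‑methylated. The fallback separates reduction and alkylation. It sets out from 20, whose C–S bond is cleaved with aluminium amalgam Al(Hg) in wet THF to the C4–H ester acid F3 (both C4 epimers). LDA (2.2 equiv, THF, −78 °C) then deprotonates the carboxylic acid and the ester α‑C–H (the carboxylate α‑hydrogens are far less acidic), and MeI alkylates the enolate from the equatorial face, arriving at 22.

**Step 3.** The one‑pot Grignard, carbocupration and epoxide‑opening sequence is sensitive to temperature and stoichiometry, and any loss of Z purity would carry through to C9. The fallback builds the olefin by directed carbometalation of an internal alkyne. It sets out from 5, which alkylates dilithiated but‑3‑yn‑1‑ol (n‑BuLi 2 equiv, THF/DMPU; the bromide reacts, the chloride does not) to give the alkynol F4. Hydroxyl‑directed, iron‑catalysed syn carbomagnesiation (Fe(acac)3 cat., MeMgBr, THF, then aq. NH4Cl) puts the methyl group on the alkyne carbon distal to oxygen and comes back to the route at 9 with the same Z geometry.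

## Further compounds

F1 | step 8 | (3R,6Z,10E)-15-chloro-16-methoxy-3,7,11-trimethyl-15-(4-methylbenzenesulfinyl)-16-oxohexadeca-6,10-dienoic acid, sulfur as in 19, both C15 epimers | OC(=O)C[C@H](C)CC/C=C(/C)CC/C=C(\C)CCCC(Cl)(C(=O)OC)S(=O)c1ccc(C)cc1
F2 | step 8 | tertiary C8 chloride of 20: 2-chloro-2-methyl analogue of 20 in place of the 2-methylidene group, both C8 epimers | CC1(Cl)CC[C@H]2[C@@](C)(CCC[C@@]2(S(=O)c3ccc(C)cc3)C(=O)OC)[C@H]1CC[C@@H](C)CC(=O)O
F3 | step 9 | (3R)-5-[(1S,4aR,8aR)-5-(methoxycarbonyl)-8a-methyl-2-methylidenedecahydronaphthalen-1-yl]-3-methylpentanoic acid, both C5 epimers | C=C1CC[C@H]2[C@@](C)(CCCC2C(=O)OC)[C@H]1CC[C@@H](C)CC(=O)O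
F4 | step 3 | (7E)-11-chloro-8-methylundec-7-en-3-yn-1-ol | OCCC#CCC/C=C(\C)CCCCl
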